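**Compound numbering used throughout.** Each half is numbered C1 (CH bearing isopropyl), C2, C3, C4 (carbinol carbon), C5 and C6 (ring-fusion carbons), C7=C8, C9 (lactone OCH2), O10, C11 (lactone C=O), C12 (carboxyl on C8), C13 (CH2O on C4). Primes mark the alcohol half. Series A (compounds 6–22) gives the acyl half, series B (23–39) its mirror image.

## The problem

Compound 42 is an unsymmetrical ester of two mirror-image sesquiterpenoid halves: the C12 carboxyl of one acylates the primary C13' hydroxyl of its antipode. Both enantiomeric series must therefore be made and joined, and homochiral dimers must be kept out. Each half is a cyclohexane (C1–C6) trans-fused at C5/C6 to an unsaturated seven-membered lactone (C5–C11(=O)–O10–C9–C8=C7–C6). It has four stereocentres: C1, C4 (equatorial OH, axial CH2OH), C5 and C6. C1 can control the rest: a cycloaddition anti to the isopropyl group sets C6, equilibration to the trans fusion sets C5, and axial attack on the locked chair sets C4. The structure is fragile. The C9–O10 bond is allylic to an acrylate (an SN2′ acceptor). The C4 hydroxyl is β and the C13 hydroxyl γ to the lactone carbonyl, so retro-aldol cleavage, C5 epimerisation and contraction to a γ-lactone are all open under base or strong acid. The enabling feature is that removal of O10 leaves a six-membered carbocycle C5–C11–C9–C8–C7–C6, a cadinane-type decalin within reach of Diels–Alder chemistry. The oxygen must then be inserted between C11 and the less substituted C9, the reverse of the Baeyer–Villiger preference, and ozonolysis of a C11=C9 silyl enol ether can do this.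

## Retrosynthesis

**Union.** Target 42 is traced through acid 41 (acetonide still on the acyl half) to the protected dimer 40, and 40 is cut at the C12(=O)–O13' ester bond into acid 22 and diol 39. This is the only bond between the halves. Cutting C8–C12 (carbonylation) or C13'–O (alkylation at a neopentyl carbon) would need metal chemistry or a displacement next to a quaternary centre. The acyl–oxygen cut asks only that a primary hydroxyl be acylated beside a tertiary one. Both fragments then come from one route run in two enantiomeric series.

**Differentiation of the halves.** Acid 22 comes from ester 21 by fluoride cleavage of a 2-(trimethylsilyl)ethyl ester. Diol 39 comes from the enantiomeric ester 38 by hydrolysis of the acetonide. One ester group and one ketal therefore serve both series, and a single reagent decides which half becomes acid and which becomes alcohol.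

**Oxygen insertion (key cut).** Lactone 21 is opened at C9–O10 and O10–C11 and reclosed as the C11=C9 bond of silyl dienol ether 17, so the oxepinone becomes a cyclohexadiene fused to ring A. A Baeyer–Villiger reaction on the C11 ketone would let the tertiary C5 migrate and place the oxygen on the wrong side. Building the lactone from an acyclic seco acid would need separate control of the C7=C8 geometry. C12 is carried as an ester before this step for three reasons: it deactivates C7=C8 toward ozone, it removes any enolisation toward C12, and it directs the preceding oxidation to C11. The forward step must cleave one of two conjugated double bonds, reduce an aldehyde beside an acrylate, and close a seven-membered ring.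

**C11 oxygen.** Dienol ether 17 comes from enone 16 by γ-enolisation. Enone 16 comes from enoate 15 by allylic oxidation at C11, the γ-position of the unsaturated ester. The alternative, bringing the C11 oxygen in with a 1-oxygenated diene, would place a leaving group β to the C4 ketone during the C5 epimerisation.

**C12 and C4.** Ester 15 is traced through acid 14 and allylic alcohol 12 to triol 11, and 11 through spiro-epoxide 10 to ketone 9. The C4–C13 bond is cut last. A sulfonium ylide adds axially to the trans-decalone, which gives the axial CH2O and equatorial oxygen of the target. A Grignard-type hydroxymethyl donor would add equatorially.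

**Decalin.** Ketone 9 is cut at C5–C11 and C6–C7 into (R)-cryptone 7 and diene 3. This removes ring B, C12 and two stereocentres at once. The forward reaction must add anti to the isopropyl group with "para" orientation and then epimerise C5.

**Starting materials.** Enone 7 comes from 3-methylbutanal 4 and but-3-en-2-one 5 by an amine-catalysed Michael/aldol sequence. Diene 3 comes from isoprene monoxide 1. The antipodal series (23–39) uses the enantiomeric catalyst and the same diene.

## Roads not taken

Alternative 1: Ring A is cut along C6–C1, C2–C3 and C4=C5. In the forward direction a chiral secondary-amine catalyst turns aldehyde A2 into an enamine that adds to nitroalkene A3. The nitronate then adds to acrolein A4 as its iminium ion, and an aldol condensation closes the ring to nitro cyclohexene carbaldehyde A1. Its merits are three bonds and three stereocentres in one metal-free step from achiral pieces, and catalyst control of absolute configuration that is normally higher than a cryptone route reaches; in that respect it is the better road. Its weak points for this target: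
- A1 holds only ring A, with C13 as an aldehyde and C7 as a protected CH2OH.
- The nitro group on C2 has to be removed.
- C11 must be added at C5 and the C4 carbinol made next to it.
- C8, C9 and C12 must be attached with a defined C7=C8 geometry before any lactone can close.

Against the better enantiocontrol, the chosen plan sets a Diels–Alder reaction that delivers ring B and C12 in one step, with C5 and C6 fixed by the ring fusion. Coupling of the two antipodal series also removes residual antipode as a separable diastereomer.

Alternative 2: The halves are cut at C8–C12 and at the C12–O bond together. A zerovalent palladium phosphine catalyst inserts into the C8–I bond of iodo-oxepinone A6, carbon monoxide A8 inserts, and the primary hydroxyl of antipodal diol A7 captures the acylpalladium to give protected dimer A5. Its merit is convergence: the carboxyl carbon and the ester are made in one step, and the acyl half needs no ester protection. It is shorter at the union than the chosen plan. Its weak points: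
- The alkenylpalladium formed from A6 has an acyloxy group on the adjacent C9 and can lose it by β-elimination.
- The allyl ester of A7 is itself ionised by zerovalent palladium.
- The precious hindered alcohol must compete for the acyl metal.
- The road says nothing about how either oxepinone ring is made, so the oxygen-insertion problem remains.

The chosen plan pays two protecting-group steps for a union by plain esterification that keeps transition metals away from two allylic carboxylates.

Alternative 3: Ring A is cut at C1–C6. A chiral copper bis(oxazoline) Lewis acid (or a simple achiral Lewis acid for the racemate) chelates acyclic alkylidene β-keto ester A10, and the prenyl alkene attacks C6 in an intramolecular ene reaction to give isopropenyl cyclohexanone β-keto ester A9. Its real advantage is that C11 arrives at the carboxyl level, so no oxygen has to be inserted and no ozone is needed; here it is better than the chosen plan. Its weak points: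
- The ketone of a β-keto ester resists the nucleophilic addition needed for the C4 carbinol, and C5 is labile.
- Three contiguous centres rest on one catalyst-controlled step with little close precedent.
- C8, C9 and C12 still have to be added by an olefination that must place C9 cis to C6.

Against the saved oxygen insertion, the chosen plan sets relative stereocontrol from the conformational behaviour of a trans-decalin, and an alkene whose position and geometry are fixed by a ring.

Key step: step 11

Remark: step 22 is the same reaction on the antipodal substrate.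

Assumption: both antipodes of the amine catalyst of steps 2 and 13 are taken as purchasable, and the sense of induction is taken from the steric-shielding model of this catalyst class.

## Steps

Step 1
Reactants: 1 2-methyl-2-vinyloxirane
Product: 3 tert-butyl(dimethyl)[(2-methylidenebut-3-en-1-yl)oxy]silane, via lithium 2-methylidenebut-3-en-1-olate 2 (not isolated)
Conditions: LiN(iPr)2, THF, −78 → 0 °C; then TBSCl, 0 °C → rt
Reagents that add atoms: tert-butyl(chloro)dimethylsilane, CC(C)(C)[Si](C)(C)Cl
Why: Base-induced isomerisation of an epoxide to an allylic alkoxide (the amide removes a methyl proton and the tertiary C–O bond opens), followed by O-silylation of the alkoxide in the same flask.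

Step 2
Reactants: 4 3-methylbutanal; 5 but-3-en-2-one
Product: 7 (4R)-4-(propan-2-yl)cyclohex-2-en-1-one, via keto aldehyde 6 (not isolated)
Conditions: (R)-2-[methoxy(diphenyl)methyl]pyrrolidine (5 mol%), ethyl 3,4-dihydroxybenzoate (20 mol%), neat, 4 °C; then aq. KOH, Bu4NOH (cat.), Et2O/THF, reflux
Reagents that add atoms: none
Why: Asymmetric enamine Michael addition followed by intramolecular aldol condensation (Robinson-type annulation); the diarylmethyl ether arm of the catalyst shields one enamine face, and the steric model predicts the (R)-aldehyde from the (R)-catalyst. This centre becomes C1 and is the only one set by a reagent.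

Step 3
Reactants: 7 (R)-cryptone; 3 silyloxymethyl diene
Product: 9 trans-fused decalone (4R,4aR,8aS), via cis-fused adduct 8 (not isolated)
Conditions: EtAlCl2 (0.3 equiv), toluene, −20 → 0 °C; work-up; NaOMe (cat.), MeOH, rt
Reagents that add atoms: none
Why: Lewis-acid-catalysed Diels–Alder reaction: the diene adds anti to the C1 isopropyl group (sets C6) with "para" orientation of its 2-substituent to give the cis-fused adduct. Methoxide then epimerises C5 through the C4 enolate to the trans-fused ketone, in which the isopropyl group and both ring-fusion bonds are equatorial.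

Step 4
Reactants: 9 trans-fused decalone
Product: 10 spiro-epoxide (1S,4R,4aR,8aS)
Conditions: Me3S+ I−, n-BuLi, THF, −10 → 0 °C
Reagents that add atoms: trimethylsulfonium iodide, C[S+](C)C.[I-]
Why: Corey–Chaykovsky epoxidation: the unstabilised sulfonium ylide adds irreversibly along the axial direction of the locked chair, the equatorial path being hindered by the peri C11 methylene. The new C4–C13 bond is therefore axial and the oxygen equatorial, the C4 configuration of the target.

Step 5
Reactants: 10 spiro-epoxide
Product: 11 triol (1S,4R,4aR,8aS)-1,6-bis(hydroxymethyl)-4-(propan-2-yl)-1,2,3,4,4a,5,8,8a-octahydronaphthalen-1-ol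
Conditions: KOH, DMSO/H2O (4:1), 100 °C
Reagents that add atoms: water, O
Why: SN2 opening of the epoxide by hydroxide at the primary C13 leaves the tertiary C4–O bond and its configuration untouched. Primary allylic tert-butyldimethylsilyl ethers are cleaved in hot aqueous DMSO, so the C12 hydroxyl is released in the same operation.

Step 6
Reactants: 11 triol
Product: 12 acetonide alcohol
Conditions: Me2C(OMe)2, PPTS (cat.), acetone, rt; aq. MeOH work-up
Reagents that add atoms: 2,2-dimethoxypropane, COC(C)(C)OC
Why: Acid-catalysed transketalisation; only the C4/C13 1,2-diol can form a five-membered dioxolane, and any mixed acetal on the C12 hydroxyl is hydrolysed in the work-up.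

Step 7
Reactants: 12 acetonide alcohol
Product: 14 acetonide acid, via enal 13 (not isolated)
Conditions: MnO2, CH2Cl2, rt; filter; NaClO2, NaH2PO4, 2-methylbut-2-ene, t-BuOH/H2O, 0 °C → rt
Reagents that add atoms: sodium chlorite, [Na+].[O-]Cl=O
Why: MnO2 oxidises only the allylic primary alcohol, and Pinnick (chlorite) oxidation takes the crude enal to the acid under buffered conditions that spare the acetonide and the alkene.

Step 8
Reactants: 14 acetonide acid
Product: 15 2-(trimethylsilyl)ethyl ester
Conditions: Me3SiCH2CH2OH, EDC·HCl, DMAP (cat.), CH2Cl2, 0 °C → rt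
Reagents that add atoms: 2-(trimethylsilyl)ethanol, C[Si](C)(C)CCO
Why: Steglich (carbodiimide/DMAP) esterification; this ester is inert to peroxide, silyl triflate, ozone and borohydride and is later removed by fluoride without touching lactone or acetonide.

Step 9
Reactants: 15 2-(trimethylsilyl)ethyl ester
Product: 16 enone (γ-oxo enoate)
Conditions: Rh2(cap)4 (cap = caprolactamate, 1 mol%), t-BuOOH (70% aq.), K2CO3 (0.5 equiv), CH2Cl2, rt
Reagents that add atoms: tert-butyl hydroperoxide, CC(C)(C)OO
Why: Radical allylic C–H oxidation: the tert-butylperoxyl radical abstracts the γ-hydrogen at C11, whose radical is delocalised onto the ester-bearing C8, in preference to the cross-conjugated C7 hydrogens. This gives the γ-oxo enoate, the known outcome for cyclohex-1-enecarboxylates.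

Step 10
Reactants: 16 enone
Product: 17 silyl dienol ether
Conditions: TBSOTf (1.2 equiv), Et3N, CH2Cl2, −78 → 0 °C
Reagents that add atoms: tert-butyldimethylsilyl trifluoromethanesulfonate, CC(C)(C)[Si](C)(C)OS(=O)(=O)C(F)(F)F
Why: Soft enolisation of the enone: the O-silylated enone should lose the axial C7 proton, because the C5 proton is tertiary, buried next to the quaternary C4, and would lead to a strained tetrasubstituted C5=C11 enol ether. With C12 at the ester level no enolisation toward C12 is possible.

Step 11
Reactants: 17 silyl dienol ether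
Product: 21 oxepinone ester of series A, via hydroperoxide silyl ester 18 (not isolated), via aldehyde silyl ester 19 (not isolated), via hydroxy acid 20 (not isolated)
Conditions: O3, CH2Cl2/MeOH (3:1), Sudan Red 7B, −78 °C; NaBH4, CeCl3·7H2O, −78 → 0 °C; pH 4 work-up; EDC·HCl, DMAP (cat.), CH2Cl2 (5 mM), rt
Reagents that add atoms: ozone, [O-][O+]=O
Why: Ozone, an electrophilic 1,3-dipole, adds to the electron-rich C11=C9 silyl enol ether bond, and the primary ozonide fragments (Criegee mechanism) into the C11 silyl ester and the C9 carbonyl oxide, which methanol traps as methoxy hydroperoxide 18. Borohydride reduces the peroxide to aldehyde 19 and, with CeCl3 (Luche conditions), reduces that aldehyde in the 1,2-sense to the allylic alcohol; the silyl ester is lost on work-up to give hydroxy acid 20. Carbodiimide activation of the C11 acid then closes the oxepinone by a 7-exo-trig acyl substitution of the C9 hydroxyl at C11, so C9–O10 is made in the ozonolysis and O10–C11 in the lactonisation. The closest known reaction type is the ozonolysis of ketone silyl enol ethers with borohydride work-up to hydroxy acids and lactones, the regiospecific counterpart of Baeyer–Villiger ring expansion. No stereocentre is formed: C5 and C6 are untouched, and the C7=C8 geometry inherited from the ring keeps C6 and C9 cis as the lactone requires. The selectivity needed is ozone for C11=C9 over C7=C8; the substrate secures it because C7=C8 is an acrylate double bond deactivated by the C12 ester while C11=C9 carries the silyloxy donor, and the dye end-point stops the gas before the slower alkene reacts. The only free hydroxyl is on C9 (C4 and C13 are held in the acetonide), so closure can only give the seven-membered lactone.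

Step 12
Reactants: 21 oxepinone ester of series A
Product: 22 oxepinone acid of series A
Conditions: Bu4NF, THF, 0 °C → rt; aq. NaH2PO4
Reagents that add atoms: none
Why: Fluoride attacks silicon and the 2-(trimethylsilyl)ethyl ester fragments to carboxylate, ethene and Me3SiF (β-elimination); lactone and acetonide are inert to fluoride at this temperature.

Step 13
Reactants: 4 3-methylbutanal; 5 but-3-en-2-one
Product: 24 (4S)-4-(propan-2-yl)cyclohex-2-en-1-one, via keto aldehyde 23 (not isolated)
Conditions: (S)-2-[methoxy(diphenyl)methyl]pyrrolidine (5 mol%), ethyl 3,4-dihydroxybenzoate (20 mol%), neat, 4 °C; then aq. KOH, Bu4NOH (cat.), Et2O/THF, reflux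
Reagents that add atoms: none
Why: As step 2 with the enantiomeric catalyst (asymmetric enamine Michael addition, then aldol condensation), which should give the (S)-enone and so C1' of the alcohol half.

Step 14
Reactants: 24 (S)-cryptone; 3 silyloxymethyl diene
Product: 26 trans-fused decalone (4S,4aS,8aR), via cis-fused adduct 25 (not isolated)
Conditions: EtAlCl2 (0.3 equiv), toluene, −20 → 0 °C; work-up; NaOMe (cat.), MeOH, rt
Reagents that add atoms: none
Why: Mirror image of step 3 (Lewis-acid Diels–Alder reaction anti to the isopropyl group, then C5' epimerisation to the trans fusion).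

Step 15
Reactants: 26 trans-fused decalone
Product: 27 spiro-epoxide (1R,4S,4aS,8aR)
Conditions: Me3S+ I−, n-BuLi, THF, −10 → 0 °C
Reagents that add atoms: trimethylsulfonium iodide, C[S+](C)C.[I-]
Why: Mirror image of step 4 (Corey–Chaykovsky epoxidation by axial attack), setting C4'.

Step 16
Reactants: 27 spiro-epoxide
Product: 28 triol (1R,4S,4aS,8aR)
Conditions: KOH, DMSO/H2O (4:1), 100 °C
Reagents that add atoms: water, O
Why: Mirror image of step 5 (hydroxide opening at the primary carbon with retention at C4', and loss of the allylic silyl ether).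

Step 17
Reactants: 28 triol
Product: 29 acetonide alcohol
Conditions: Me2C(OMe)2, PPTS (cat.), acetone, rt; aq. MeOH work-up
Reagents that add atoms: 2,2-dimethoxypropane, COC(C)(C)OC
Why: Mirror image of step 6 (transketalisation of the only 1,2-diol).

Step 18
Reactants: 29 acetonide alcohol
Product: 31 acetonide acid, via enal 30 (not isolated)
Conditions: MnO2, CH2Cl2, rt; filter; NaClO2, NaH2PO4, 2-methylbut-2-ene, t-BuOH/H2O, 0 °C → rt
Reagents that add atoms: sodium chlorite, [Na+].[O-]Cl=O
Why: Mirror image of step 7 (allylic oxidation with MnO2, then Pinnick oxidation).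

Step 19
Reactants: 31 acetonide acid
Product: 32 2-(trimethylsilyl)ethyl ester
Conditions: Me3SiCH2CH2OH, EDC·HCl, DMAP (cat.), CH2Cl2, 0 °C → rt
Reagents that add atoms: 2-(trimethylsilyl)ethanol, C[Si](C)(C)CCO
Why: Mirror image of step 8 (Steglich esterification); in this series the ester stays on until after the union.

Step 20
Reactants: 32 2-(trimethylsilyl)ethyl ester
Product: 33 enone (γ-oxo enoate)
Conditions: Rh2(cap)4 (1 mol%), t-BuOOH (70% aq.), K2CO3 (0.5 equiv), CH2Cl2, rt
Reagents that add atoms: tert-butyl hydroperoxide, CC(C)(C)OO
Why: Mirror image of step 9 (radical allylic oxidation at the γ-position C11').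

Step 21
Reactants: 33 enone
Product: 34 silyl dienol ether
Conditions: TBSOTf (1.2 equiv), Et3N, CH2Cl2, −78 → 0 °C
Reagents that add atoms: tert-butyldimethylsilyl trifluoromethanesulfonate, CC(C)(C)[Si](C)(C)OS(=O)(=O)C(F)(F)F
Why: Mirror image of step 10 (soft enolisation toward C7').

Step 22
Reactants: 34 silyl dienol ether
Product: 38 oxepinone ester of series B, via hydroperoxide silyl ester 35 (not isolated), via aldehyde silyl ester 36 (not isolated), via hydroxy acid 37 (not isolated)
Conditions: O3, CH2Cl2/MeOH (3:1), Sudan Red 7B, −78 °C; NaBH4, CeCl3·7H2O, −78 → 0 °C; pH 4 work-up; EDC·HCl, DMAP (cat.), CH2Cl2 (5 mM), rt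
Reagents that add atoms: ozone, [O-][O+]=O
Why: The key step on the antipode: ozonolysis of the C11'=C9' silyl enol ether bond, Luche-type reduction of the C9' aldehyde and 7-exo-trig lactonisation, with the same selectivity arguments as in step 11.

Step 23
Reactants: 38 oxepinone ester of series B
Product: 39 oxepinone diol of series B
Conditions: AcOH/THF/H2O (3:1:1), rt → 35 °C
Reagents that add atoms: none
Why: Acid-catalysed hydrolysis of the isopropylidene ketal; the esters are stable to aqueous acetic acid. The exposure is kept short and cool because the freed C13' hydroxyl sits γ to the lactone carbonyl, and the diol is acylated at once in step 24.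

Step 24
Reactants: 22 oxepinone acid of series A; 39 oxepinone diol of series B
Product: 40 protected dimer
Conditions: EDC·HCl, DMAP (0.2 equiv), CH2Cl2, 0 °C → rt
Reagents that add atoms: none
Why: Carbodiimide esterification in which only the primary C13' hydroxyl is acylated, the tertiary C4' hydroxyl being inert. Residual antipode carried from steps 2 and 13 ends up in the homochiral diastereomer, which is separable here, so the heterochiral dimer gains in enantiomeric purity.

Step 25
Reactants: 40 protected dimer
Product: 41 dimer acid (acetonide retained)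
Conditions: Bu4NF, THF, 0 °C; aq. NaH2PO4
Reagents that add atoms: none
Why: Fluoride-induced fragmentation of the 2-(trimethylsilyl)ethyl ester as in step 12; the acetonide keeps the C13 hydroxyl of the acyl half masked while a basic reagent is present.

Step 26
Reactants: 41 dimer acid
Product: 42 CNP0340505.1
Conditions: AcOH/THF/H2O (3:1:1), rt → 35 °C; freeze-dry
Reagents that add atoms: none
Why: Mild acid hydrolysis of the isopropylidene ketal releases the C4/C13 diol; it is placed last so that the γ-hydroxy lactone of the acyl half is exposed only once and never to base.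

## Compound list

1 | 2-methyl-2-vinyloxirane (isoprene monoxide, racemic) | CC1(C=C)CO1 | starting material
2 | lithium 2-methylidenebut-3-en-1-olate | [Li+].[O-]CC(=C)C=C | intermediate
3 | tert-butyl(dimethyl)[(2-methylidenebut-3-en-1-yl)oxy]silane | C=CC(=C)CO[Si](C)(C)C(C)(C)C | intermediate
4 | 3-methylbutanal | CC(C)CC=O | starting material
5 | but-3-en-2-one | CC(=O)C=C | starting material
6 | (2R)-5-oxo-2-(propan-2-yl)hexanal | CC(C)[C@H](C=O)CCC(C)=O | intermediate
7 | (4R)-4-(propan-2-yl)cyclohex-2-en-1-one, (R)-cryptone | CC(C)[C@H]1CCC(=O)C=C1 | intermediate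
8 | cis-fused adduct, (4R,4aR,8aR)-6-{[tert-butyl(dimethyl)silyl]oxymethyl}-4-(propan-2-yl)-3,4,4a,5,8,8a-hexahydronaphthalen-1(2H)-one | CC(C)[C@H]1CCC(=O)[C@@H]2CC=C(CO[Si](C)(C)C(C)(C)C)C[C@H]12 | intermediate
9 | trans-fused decalone, (4R,4aR,8aS)-6-{[tert-butyl(dimethyl)silyl]oxymethyl}-4-(propan-2-yl)-3,4,4a,5,8,8a-hexahydronaphthalen-1(2H)-one | CC(C)[C@H]1CCC(=O)[C@H]2CC=C(CO[Si](C)(C)C(C)(C)C)C[C@H]12 | intermediate
10 | (1S,4R,4aR,8aS)-6-{[tert-butyl(dimethyl)silyl]oxymethyl}-4-(propan-2-yl)-3,4,4a,5,8,8a-hexahydro-2H-spiro[naphthalene-1,2'-oxirane] (epoxide CH2 axial) | CC(C)[C@H]1CC[C@@]3(CO3)[C@H]2CC=C(CO[Si](C)(C)C(C)(C)C)C[C@H]12 | intermediate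
11 | (1S,4R,4aR,8aS)-1,6-bis(hydroxymethyl)-4-(propan-2-yl)-1,2,3,4,4a,5,8,8a-octahydronaphthalen-1-ol | CC(C)[C@H]1CC[C@@](O)(CO)[C@H]2CC=C(CO)C[C@H]12 | intermediate
12 | acetonide alcohol: 11 with the C4/C13 diol as isopropylidene ketal and C12 as free CH2OH, (1R,4S,5S,6R) | CC(C)[C@H]1CC[C@@]3(COC(C)(C)O3)[C@H]2CC=C(CO)C[C@H]12 | intermediate
13 | enal: C12 aldehyde of 12 | CC(C)[C@H]1CC[C@@]3(COC(C)(C)O3)[C@H]2CC=C(C=O)C[C@H]12 | intermediate
14 | acetonide acid: C12 carboxylic acid of 12 | CC(C)[C@H]1CC[C@@]3(COC(C)(C)O3)[C@H]2CC=C(C(=O)O)C[C@H]12 | intermediate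
15 | 2-(trimethylsilyl)ethyl ester of 14 | CC(C)[C@H]1CC[C@@]3(COC(C)(C)O3)[C@H]2CC=C(C(=O)OCC[Si](C)(C)C)C[C@H]12 | intermediate
16 | enone: 15 with C11 as ketone conjugated to C9=C8, (1R,4S,5S,6R) | CC(C)[C@H]1CC[C@@]3(COC(C)(C)O3)[C@H]2C(=O)C=C(C(=O)OCC[Si](C)(C)C)C[C@H]12 | intermediate
17 | silyl dienol ether: C11–OTBS, C11=C9 and C8=C7 double bonds, C8–CO2CH2CH2SiMe3, acetonide, (1R,4S,5S,6S) | CC(C)[C@H]1CC[C@@]3(COC(C)(C)O3)[C@H]2C(O[Si](C)(C)C(C)(C)C)=CC(C(=O)OCC[Si](C)(C)C)=C[C@H]12 | intermediate
18 | hydroperoxide silyl ester: ring B opened, C11 as CO2TBS on C5, C6 bearing (E)-CH=C(CO2CH2CH2SiMe3)CH(OMe)OOH | CC(C)[C@H]1CC[C@@]3(COC(C)(C)O3)[C@@H](C(=O)O[Si](C)(C)C(C)(C)C)[C@@H]1/C=C(\C(OC)OO)/C(=O)OCC[Si](C)(C)C | intermediate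
19 | aldehyde silyl ester: as 18 with C9 as CHO | CC(C)[C@H]1CC[C@@]3(COC(C)(C)O3)[C@@H](C(=O)O[Si](C)(C)C(C)(C)C)[C@@H]1/C=C(\C=O)/C(=O)OCC[Si](C)(C)C | intermediate
20 | hydroxy acid: C11 as CO2H, C9 as CH2OH, (1R,4S,5S,6S,7E) | CC(C)[C@H]1CC[C@@]3(COC(C)(C)O3)[C@@H](C(=O)O)[C@@H]1/C=C(\CO)/C(=O)OCC[Si](C)(C)C | intermediate
21 | oxepinone ester of series A: lactone C5–C11(=O)–O10–C9H2–C8=C7–C6, C8–CO2CH2CH2SiMe3, acetonide, (1R,4S,5S,6S) | CC(C)[C@H]1CC[C@@]3(COC(C)(C)O3)[C@H]2C(=O)OCC(C(=O)OCC[Si](C)(C)C)=C[C@H]12 | intermediate
22 | oxepinone acid of series A: 21 with C12 as CO2H | CC(C)[C@H]1CC[C@@]3(COC(C)(C)O3)[C@H]2C(=O)OCC(C(=O)O)=C[C@H]12 | intermediate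
23 | (2S)-5-oxo-2-(propan-2-yl)hexanal | CC(C)[C@@H](C=O)CCC(C)=O | intermediate
24 | (4S)-4-(propan-2-yl)cyclohex-2-en-1-one, (S)-cryptone | CC(C)[C@@H]1CCC(=O)C=C1 | intermediate
25 | enantiomer of 8, (4S,4aS,8aS) | CC(C)[C@@H]1CCC(=O)[C@H]2CC=C(CO[Si](C)(C)C(C)(C)C)C[C@@H]12 | intermediate
26 | enantiomer of 9, (4S,4aS,8aR) | CC(C)[C@@H]1CCC(=O)[C@@H]2CC=C(CO[Si](C)(C)C(C)(C)C)C[C@@H]12 | intermediate
27 | enantiomer of 10, (1R,4S,4aS,8aR) | CC(C)[C@@H]1CC[C@]3(CO3)[C@@H]2CC=C(CO[Si](C)(C)C(C)(C)C)C[C@@H]12 | intermediate
28 | enantiomer of 11, (1R,4S,4aS,8aR) | CC(C)[C@@H]1CC[C@](O)(CO)[C@@H]2CC=C(CO)C[C@@H]12 | intermediate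
29 | enantiomer of 12 | CC(C)[C@@H]1CC[C@]3(COC(C)(C)O3)[C@@H]2CC=C(CO)C[C@@H]12 | intermediate
30 | enantiomer of 13 | CC(C)[C@@H]1CC[C@]3(COC(C)(C)O3)[C@@H]2CC=C(C=O)C[C@@H]12 | intermediate
31 | enantiomer of 14 | CC(C)[C@@H]1CC[C@]3(COC(C)(C)O3)[C@@H]2CC=C(C(=O)O)C[C@@H]12 | intermediate
32 | enantiomer of 15 | CC(C)[C@@H]1CC[C@]3(COC(C)(C)O3)[C@@H]2CC=C(C(=O)OCC[Si](C)(C)C)C[C@@H]12 | intermediate
33 | enantiomer of 16 | CC(C)[C@@H]1CC[C@]3(COC(C)(C)O3)[C@@H]2C(=O)C=C(C(=O)OCC[Si](C)(C)C)C[C@@H]12 | intermediate
34 | enantiomer of 17 | CC(C)[C@@H]1CC[C@]3(COC(C)(C)O3)[C@@H]2C(O[Si](C)(C)C(C)(C)C)=CC(C(=O)OCC[Si](C)(C)C)=C[C@@H]12 | intermediate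
35 | enantiomer of 18 | CC(C)[C@@H]1CC[C@]3(COC(C)(C)O3)[C@H](C(=O)O[Si](C)(C)C(C)(C)C)[C@H]1/C=C(\C(OC)OO)/C(=O)OCC[Si](C)(C)C | intermediate
36 | enantiomer of 19 | CC(C)[C@@H]1CC[C@]3(COC(C)(C)O3)[C@H](C(=O)O[Si](C)(C)C(C)(C)C)[C@H]1/C=C(\C=O)/C(=O)OCC[Si](C)(C)C | intermediate
37 | enantiomer of 20 | CC(C)[C@@H]1CC[C@]3(COC(C)(C)O3)[C@H](C(=O)O)[C@H]1/C=C(\CO)/C(=O)OCC[Si](C)(C)C | intermediate
38 | oxepinone ester of series B, enantiomer of 21, (1S,4R,5R,6R) | CC(C)[C@@H]1CC[C@]3(COC(C)(C)O3)[C@@H]2C(=O)OCC(C(=O)OCC[Si](C)(C)C)=C[C@@H]12 | intermediate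
39 | oxepinone diol of series B: 38 with free C4' OH and C13' CH2OH | CC(C)[C@@H]1CC[C@](O)(CO)[C@@H]2C(=O)OCC(C(=O)OCC[Si](C)(C)C)=C[C@@H]12 | intermediate
40 | protected dimer: C12 acyl of 22 on O13' of 39 (acetonide on acyl half; 2-(trimethylsilyl)ethyl ester and free C4' OH on alcohol half) | CC(C)[C@H]1CC[C@@]5(COC(C)(C)O5)[C@H]2C(=O)OCC(C(=O)OC[C@@]3(O)CC[C@@H](C(C)C)[C@@H]4C=C(C(=O)OCC[Si](C)(C)C)COC(=O)[C@H]43)=C[C@H]12 | intermediate
41 | dimer acid: 40 with C12' as CO2H, acetonide retained | CC(C)[C@H]1CC[C@@]5(COC(C)(C)O5)[C@H]2C(=O)OCC(C(=O)OC[C@@]3(O)CC[C@@H](C(C)C)[C@@H]4C=C(C(=O)O)COC(=O)[C@H]43)=C[C@H]12 | intermediate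
42 | CNP0340505.1 | CC(C)[C@H]1CC[C@@](O)(CO)[C@H]2C(=O)OCC(C(=O)OC[C@@]3(O)CC[C@@H](C(C)C)[C@@H]4C=C(C(=O)O)COC(=O)[C@H]43)=C[C@H]12 | target

## Step count and least certain steps

Total: 26 steps (1 for the diene, 11 in each antipodal series, 3 from the union on). Longest linear sequence: 14 steps (steps 2–12 or 13–23, then 24–26).

**Step 11 (key step; step 22 is the same reaction).** The most likely failure is loss of site selectivity: ozone may also attack the C7=C8 bond of the diene, or the carbonyl oxide may react with the neighbouring alkene. After that, hydride may add in the conjugate sense to the formyl acrylate, and the hydroxy acid may oligomerise in place of closing the seven-membered ring. Fallback: set out from 17 (and from 34) and cleave the C9–C11 bond in two polar steps. Rubottom oxidation with a peracid, which is far more selective for the enol ether than ozone, followed by desilylation on work-up gives the C9 hydroxy ketone F1 (antipode: hydroxy ketone F3). NaIO4 in aqueous THF cleaves it to the aldehyde acid F2 (antipode: aldehyde acid F4). Reduction with NaBH4/CeCl3·7H2O and carbodiimide closure as in step 11 then return to 21 (and 38).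

**Step 10 (and step 21).** Proton loss from the O-silylated enone may occur at C5 and not at C7, since the ester on C8 disfavours positive charge at C8; the result would be the cross-conjugated enol ether or epimerisation at the ring fusion. Opening of the acetonide by the silyl triflate is a lesser risk. Fallback: set out from 16 (and 33) and deconjugate first. Equilibration to the extended potassium dienolate with KOtBu and inverse quench into cold acetic acid should protonate C9 and give the deconjugated keto ester F5 (antipode: keto ester F6), in which C9 is a methylene flanked by the ketone and the acrylate. Its soft enolisation can only go toward C9 and returns to 17 (and 34).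

**Step 9 (and step 20).** Hydrogen abstraction at C11 may be slow because C11 is neopentyl-like, and abstraction at C7 or next to the acetonide oxygen may compete. Fallback: set out from 15 (and 32) and replace direct oxygenation by halogenation and substitution. Wohl–Ziegler bromination (N-bromosuccinimide, radical initiator) gives the C11 bromide F7 (antipode: bromide F8). Kornblum oxidation (AgBF4, DMSO, then Et3N) converts it to 16 (and 33).

**Step 26 (and its counterpart step 23).** Acyl transfer is the danger: under acid the freed C13 hydroxyl can attack the lactone carbonyl and contract the seven-membered lactone to a γ-lactone. Fallback: set out from 41 and open the ketal under aprotic silylating conditions. Trimethylsilyl triflate with iPr2NEt at low temperature should fragment the dioxolane, so that the C13 oxygen leaves as a silyl ether and the C4 oxygen as an isopropenyl ether, giving the silylated isopropenyl ether F9 (free acid and tertiary hydroxyl silylated as well; drawn with silicon on the primary oxygen). Brief stirring with pH 5 citrate buffer in THF/MeOH at 0 °C hydrolyses the enol ether, silyl ethers and silyl ester and returns to 42.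

## Further compounds

F1 | step 11 | C9 hydroxy ketone (C11 ketone, C9–OH, C7=C8 enoate, acetonide) | CC(C)[C@H]1CC[C@@]3(COC(C)(C)O3)[C@H]2C(=O)C(O)C(C(=O)OCC[Si](C)(C)C)=C[C@H]12
F2 | step 11 | aldehyde acid (C11 CO2H, C9 CHO, 7E) | CC(C)[C@H]1CC[C@@]3(COC(C)(C)O3)[C@@H](C(=O)O)[C@@H]1/C=C(\C=O)/C(=O)OCC[Si](C)(C)C
F3 | step 11 | enantiomer of F1 | CC(C)[C@@H]1CC[C@]3(COC(C)(C)O3)[C@@H]2C(=O)C(O)C(C(=O)OCC[Si](C)(C)C)=C[C@@H]12
F4 | step 11 | enantiomer of F2 | CC(C)[C@@H]1CC[C@]3(COC(C)(C)O3)[C@H](C(=O)O)[C@H]1/C=C(\C=O)/C(=O)OCC[Si](C)(C)C
F5 | step 10 | deconjugated keto ester (C11 ketone, C9 methylene, C7=C8 enoate) | CC(C)[C@H]1CC[C@@]3(COC(C)(C)O3)[C@H]2C(=O)CC(C(=O)OCC[Si](C)(C)C)=C[C@H]12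
F6 | step 10 | enantiomer of F5 | CC(C)[C@@H]1CC[C@]3(COC(C)(C)O3)[C@@H]2C(=O)CC(C(=O)OCC[Si](C)(C)C)=C[C@@H]12
F7 | step 9 | C11 bromide of 15 | CC(C)[C@H]1CC[C@@]3(COC(C)(C)O3)[C@H]2C(Br)C=C(C(=O)OCC[Si](C)(C)C)C[C@H]12
F8 | step 9 | enantiomer of F7 | CC(C)[C@@H]1CC[C@]3(COC(C)(C)O3)[C@@H]2C(Br)C=C(C(=O)OCC[Si](C)(C)C)C[C@@H]12
F9 | step 26 | silylated isopropenyl ether of the dimer (C13–OSiMe3, C4–O-isopropenyl, C4'–OSiMe3, trimethylsilyl ester) | CC(C)[C@H]1CC[C@@](OC(C)=C)(CO[Si](C)(C)C)[C@H]2C(=O)OCC(C(=O)OC[C@@]3(O[Si](C)(C)C)CC[C@@H](C(C)C)[C@@H]4C=C(C(=O)O[Si](C)(C)C)COC(=O)[C@H]43)=C[C@H]12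
A1 | alternative 1 | nitro cyclohexene carbaldehyde | O=CC1=C[C@H](COCc2ccc(OC)cc2)[C@@H](C(C)C)[C@H]([N+](=O)[O-])C1
A2 | alternative 1 | 3-[(4-methoxyphenyl)methoxy]propanal | O=CCCOCc1ccc(OC)cc1
A3 | alternative 1 | (E)-3-methyl-1-nitrobut-1-ene | CC(C)/C=C/[N+](=O)[O-]
A4 | alternative 1 | acrolein | C=CC=O
A5 | alternative 2 | protected dimer (acetonide, allyl ester) | CC(C)[C@H]1CC[C@@]5(COC(C)(C)O5)[C@H]2C(=O)OCC(C(=O)OC[C@@]3(O)CC[C@@H](C(C)C)[C@@H]4C=C(C(=O)OCC=C)COC(=O)[C@H]43)=C[C@H]12
A6 | alternative 2 | iodo-oxepinone (C8–I, acetonide) | CC(C)[C@H]1CC[C@@]3(COC(C)(C)O3)[C@H]2C(=O)OCC(I)=C[C@H]12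
A7 | alternative 2 | antipodal diol allyl ester | OC[C@@]1(O)CC[C@@H](C(C)C)[C@@H]2C=C(C(=O)OCC=C)COC(=O)[C@H]21
A8 | alternative 2 | carbon monoxide | [C-]#[O+]
A9 | alternative 3 | isopropenyl cyclohexanone β-keto ester | CC(=C)[C@H]1CCC(=O)[C@@H](C(=O)OC)[C@@H]1COCc1ccccc1
A10 | alternative 3 | methyl 2-[2-(benzyloxy)ethylidene]-7-methyl-3-oxooct-6-enoate | CC(C)=CCCC(=O)C(C(=O)OC)=CCOCc1ccccc1
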